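## Retrosynthetic overview

1. The target (17) comes from its 4'-O-TBS ether 16 by a near-neutral aryl silyl ether cleavage.
2. 16 is made from the open-chain δ-hydroxy triketo ester 13 in one flask. Ring C closes first (carbinol O onto the C8a ketone). Ring A then closes by C4a–C5 bond formation from an acylketene.
3. 13 comes from a terminal Claisen union of the trianion of prenylated diketo ester 12 (C4a, C8a, C8, C7, C6, C5) with (S)-β-hydroxy ester 7 (C2–C4). The only stereocentre is set by a catalytic asymmetric acetate aldol on aldehyde 4.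
4. 12 comes from tert-butyl acetoacetate, prenyl bromide and an acetyl Weinreb amide. 4 comes from 4-hydroxybenzaldehyde and geranyl bromide.
5. Ring order: B is bought, then C, then A, with C and A formed in the same operation.

Abbreviations in names: geranyl = (2E)-3,7-dimethylocta-2,6-dien-1-yl; prenyl = 3-methylbut-2-en-1-yl; TBS = tert-butyldimethylsilyl; Ar = 4-(TBS-oxy)-3-geranylphenyl.

Assumption: the (S,S)-bisphosphoramide is taken as the antipode that gives Si-face (3S) addition to aldehyde 4; if Mosher analysis of 7 shows 3R, the (R,R)-catalyst is used and nothing else changes.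

## Route

Step 1
Reactants: 1 4-hydroxybenzaldehyde; 2 geranyl bromide
Product: 3 3-geranyl-4-hydroxybenzaldehyde
Conditions: KOH (1.1 equiv), H2O, rt, 24 h
Reagents that add atoms: none
Why: Phenoxide ortho C-allylation (SN2 at the primary allylic bromide, so the E-alkene is kept): in water the phenoxide oxygen is hydrogen-bonded, so the ring carbon ortho to O competes with O-alkylation while the para position is blocked by CHO, and the O-geranyl ether by-product is separated.

Step 2
Reactants: 3 3-geranyl-4-hydroxybenzaldehyde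
Product: 4 4-(TBS-oxy)-3-geranylbenzaldehyde
Conditions: TBSCl (1.1 equiv), imidazole (1.5 equiv), DMF, rt
Reagents that add atoms: tert-butyldimethylsilyl chloride, CC(C)(C)[Si](C)(C)Cl
Why: Imidazole-mediated silylation of the only OH masks the acidic phenol for the aldol and polyanion steps.

Step 3
Reactants: 4 4-(TBS-oxy)-3-geranylbenzaldehyde; 5 tert-butyl[(1-methoxyethenyl)oxy]dimethylsilane
Product: 7 methyl (3S)-3-Ar-3-hydroxypropanoate, via trichlorosilyl ether 6 (not isolated)
Conditions: 5 (1.2 equiv), SiCl4 (1.1 equiv), (S,S)-BINAM-derived bisphosphoramide (5 mol%), i-Pr2NEt (10 mol%), CH2Cl2, −78 °C; sat. aq NaHCO3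
Reagents that add atoms: silicon tetrachloride, Cl[Si](Cl)(Cl)Cl (its atoms stay only in 6)
Why: Lewis-base-catalysed Mukaiyama acetate aldol (SiCl4 with a chiral phosphoramide), which works best with aromatic aldehydes; the chiral trichlorosilyl cation binds the aldehyde and leaves only its Si face open to the ketene acetal, which sets the single stereocentre (3S, the future C2) under catalyst control.

Step 4
Reactants: 8 tert-butyl acetoacetate; 9 prenyl bromide
Product: 10 tert-butyl 2-acetyl-5-methylhex-4-enoate (racemic)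
Conditions: NaH (1.05 equiv), THF, 0 °C; then 9 (1.0 equiv), 0 °C → rt
Reagents that add atoms: none
Why: Acetoacetic ester mono-C-alkylation of the β-keto ester enolate with a reactive allylic bromide; the new centre is racemic and later becomes an sp2 ring carbon.

Step 5
Reactants: 10 tert-butyl 2-acetyl-5-methylhex-4-enoate; 11 N-methoxy-N-methylacetamide
Product: 12 tert-butyl 2-prenyl-3,5-dioxohexanoate (racemic, enolised)
Conditions: LDA (2.2 equiv), THF, −78 → 0 °C; then 11 (1.0 equiv), −78 → 0 °C; sat. aq NH4Cl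
Reagents that add atoms: none
Why: Huckin–Weiler γ-acylation: the β-keto ester dianion reacts at its more basic terminal carbon, and the Weinreb amide gives a chelated adduct that releases the 1,3-diketone only on work-up, so there is no over-addition.

Step 6
Reactants: 12 tert-butyl 2-prenyl-3,5-dioxohexanoate; 7 methyl (3S)-3-Ar-3-hydroxypropanoate
Product: 13 tert-butyl (9S)-9-Ar-9-hydroxy-2-prenyl-3,5,7-trioxononanoate (C2 epimers, enolised, used at once)
Conditions: 12 (3.0 equiv), LDA (9.2 equiv), THF, −78 → 0 °C; then 7 (1.0 equiv), −78 → −20 °C, 2 h; AcOH/THF quench at −78 °C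
Reagents that add atoms: none
Why: Harris-type terminal Claisen acylation of a 1,3,5-tricarbonyl trianion, which reacts only at its most basic terminal carbanion; 7 is carried as its lithium alkoxide (as in Claisen condensations of unprotected β-hydroxy esters), which cannot β-eliminate and keeps the carbinol stereocentre intact at low temperature.

Step 7
Reactants: 13 tert-butyl (9S)-9-Ar-9-hydroxy-2-prenyl-3,5,7-trioxononanoate
Product: 16 (2S)-2-Ar-5,7-dihydroxy-6-prenyl-2,3-dihydro-4H-chromen-4-one, via dihydropyranone 14 (not isolated), via acylketene 15 (not isolated)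
Conditions: TFA (2 equiv), CH2Cl2, 0 °C, 30 min; evaporate from toluene; then m-xylene (0.01 M), 135 °C, N2 sweep, 1–2 h (one flask)
Reagents that add atoms: none
Why: Proposed new method: TFA closes the δ-hydroxy-β-diketone to the 2,3-dihydro-4H-pyran-4-one 14 (ring C; the C–O bond at the stereocentre is never broken, so 2S is retained), then heat expels tert-butanol from the β-keto tert-butyl ester to give the α-prenyl acylketene 15, whose ketene carbon can reach only the nucleophilic C5 of the vinylogous ester through a six-membered array (6π-electrocyclisation of the enol form or stepwise C-acylation), and enolisation of the resulting cyclohexadienone gives the phloroglucinol ring A with prenyl fixed between the two OH groups; the closest known reactions are the acid cyclodehydration of δ-hydroxy-β-diketones, thermal acylketene formation from tert-butyl β-keto esters or dioxinones followed by aromatisation, and the dienylketene ring closure of the Danheiser benzannulation.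

Step 8
Reactants: 16 (2S)-2-Ar-5,7-dihydroxy-6-prenyl-2,3-dihydro-4H-chromen-4-one
Product: 17 (2S)-2-(3-geranyl-4-hydroxyphenyl)-5,7-dihydroxy-6-prenyl-2,3-dihydro-4H-chromen-4-one
Conditions: KHF2 (2.5 equiv), MeOH, rt, 1 h
Reagents that add atoms: none
Why: Fluoride cleavage of the aryl silyl ether with near-neutral KHF2, which is selective for phenolic TBS ethers and avoids the basic conditions that would open the flavanone to the chalcone and racemise C2.

## Compound list

1 | 4-hydroxybenzaldehyde | O=Cc1ccc(O)cc1 | starting material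
2 | geranyl bromide, (2E)-1-bromo-3,7-dimethylocta-2,6-diene | BrC/C=C(\C)CCC=C(C)C | starting material
3 | 3-geranyl-4-hydroxybenzaldehyde | CC(C)=CCC/C(C)=C/Cc1cc(C=O)ccc1O | intermediate
4 | 4-(TBS-oxy)-3-geranylbenzaldehyde | CC(C)=CCC/C(C)=C/Cc1cc(C=O)ccc1O[Si](C)(C)C(C)(C)C | intermediate
5 | tert-butyl[(1-methoxyethenyl)oxy]dimethylsilane | C=C(OC)O[Si](C)(C)C(C)(C)C | starting material
6 | methyl (3S)-3-Ar-3-[(trichlorosilyl)oxy]propanoate | CC(C)=CCC/C(C)=C/Cc1cc([C@@H](O[Si](Cl)(Cl)Cl)CC(=O)OC)ccc1O[Si](C)(C)C(C)(C)C | intermediate (not isolated)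
7 | methyl (3S)-3-Ar-3-hydroxypropanoate | CC(C)=CCC/C(C)=C/Cc1cc([C@@H](O)CC(=O)OC)ccc1O[Si](C)(C)C(C)(C)C | intermediate
8 | tert-butyl acetoacetate | CC(=O)CC(=O)OC(C)(C)C | starting material
9 | prenyl bromide, 1-bromo-3-methylbut-2-ene | CC(C)=CCBr | starting material
10 | tert-butyl 2-acetyl-5-methylhex-4-enoate (racemic) | CC(=O)C(CC=C(C)C)C(=O)OC(C)(C)C | intermediate
11 | N-methoxy-N-methylacetamide | CC(=O)N(C)OC | starting material
12 | tert-butyl 2-prenyl-3,5-dioxohexanoate (racemic) | CC(=O)CC(=O)C(CC=C(C)C)C(=O)OC(C)(C)C | intermediate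
13 | tert-butyl (9S)-9-Ar-9-hydroxy-2-prenyl-3,5,7-trioxononanoate (C2 epimers) | CC(C)=CCC/C(C)=C/Cc1cc([C@@H](O)CC(=O)CC(=O)CC(=O)C(CC=C(C)C)C(=O)OC(C)(C)C)ccc1O[Si](C)(C)C(C)(C)C | intermediate
14 | tert-butyl 4-[(2S)-2-Ar-4-oxo-3,4-dihydro-2H-pyran-6-yl]-3-oxo-2-prenylbutanoate | CC(C)=CCC/C(C)=C/Cc1cc([C@@H]2CC(=O)C=C(CC(=O)C(CC=C(C)C)C(=O)OC(C)(C)C)O2)ccc1O[Si](C)(C)C(C)(C)C | intermediate (not isolated)
15 | (2S)-2-Ar-6-[6-methyl-2-oxo-3-(oxomethylidene)hept-5-en-1-yl]-2,3-dihydro-4H-pyran-4-one (acylketene) | CC(C)=CCC/C(C)=C/Cc1cc([C@@H]2CC(=O)C=C(CC(=O)C(CC=C(C)C)=C=O)O2)ccc1O[Si](C)(C)C(C)(C)C | intermediate (not isolated)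
16 | (2S)-2-Ar-5,7-dihydroxy-6-prenyl-2,3-dihydro-4H-chromen-4-one | CC(C)=CCC/C(C)=C/Cc1cc([C@@H]2CC(=O)c3c(cc(O)c(CC=C(C)C)c3O)O2)ccc1O[Si](C)(C)C(C)(C)C | intermediate
17 | (2S)-2-(3-geranyl-4-hydroxyphenyl)-5,7-dihydroxy-6-prenyl-2,3-dihydro-4H-chromen-4-one | CC(C)=CCC/C(C)=C/Cc1cc([C@@H]2CC(=O)c3c(cc(O)c(CC=C(C)C)c3O)O2)ccc1O | target

## Step count and risks

Total steps: 8. Longest linear sequence: 6 (steps 1, 2, 3, 6, 7, 8); steps 4 and 5 build the side fragment.

Three steps most likely to fail:

Step 7 (two-ring cascade). The acid stage could give some γ-pyrone or benzylic dehydration, and the thermal stage could give intermolecular ketene trapping, decarboxylation or erosion of ee at 135 °C. The fallback sets out from 14, isolated after the TFA stage, and replaces the thermal ester-to-ketene event by low-temperature carboxyl activation. Selective tert-butyl ester cleavage (85% aq H3PO4, toluene, rt) gives 4-[(2S)-2-Ar-4-oxo-3,4-dihydro-2H-pyran-6-yl]-3-oxo-2-prenylbutanoic acid F5. Trifluoroacetic anhydride and 2,6-lutidine (CH2Cl2, −20 → 0 °C) convert it through the mixed trifluoroacetic anhydride F6 into the same acylketene 15 below 0 °C. This closes onto C5 of the pyranone, and a cold NaHCO3 work-up cleaves any aryl trifluoroacetate. The fallback comes back to the route at 16.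

Step 6 (trianion Claisen with an unprotected β-hydroxy methyl ester). Proton transfer, retro-aldol or slow addition to the ester could lower the yield. The fallback sets out from 7 and changes the acyl donor and the protection. Aminolysis (MeONHMe·HCl, i-PrMgCl, THF, −20 °C) gives (3S)-3-Ar-3-hydroxy-N-methoxy-N-methylpropanamide F2. Silylation (TESCl, imidazole) gives (3S)-3-Ar-N-methoxy-N-methyl-3-(triethylsilyloxy)propanamide F3. The trianion of 12 (1.5 equiv) adds once to this amide to give tert-butyl (9S)-9-Ar-2-prenyl-3,5,7-trioxo-9-(triethylsilyloxy)nonanoate F4. The TFA stage of step 7 then removes the triethylsilyl group and cyclises, so the fallback comes back to the route at 14.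

Step 1 (direct ortho C-geranylation). O-alkylation and dialkylation can dominate. The fallback sets out from 1. Bromination (Br2, AcOH, 0 °C) gives 3-bromo-4-hydroxybenzaldehyde F1. A ligand-controlled α-selective allyl–aryl Suzuki–Miyaura coupling with (E)-geranylboronic acid pinacol ester (Pd(OAc)2, bulky biarylphosphine, K3PO4, THF/H2O, 40 °C) installs the geranyl group at the brominated carbon. The fallback comes back to the route at 3.

## Further compounds

F1 | step 1 | 3-bromo-4-hydroxybenzaldehyde | O=Cc1ccc(O)c(Br)c1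
F2 | step 6 | (3S)-3-Ar-3-hydroxy-N-methoxy-N-methylpropanamide | CC(C)=CCC/C(C)=C/Cc1cc([C@@H](O)CC(=O)N(C)OC)ccc1O[Si](C)(C)C(C)(C)C
F3 | step 6 | (3S)-3-Ar-N-methoxy-N-methyl-3-(triethylsilyloxy)propanamide | CC(C)=CCC/C(C)=C/Cc1cc([C@@H](O[Si](CC)(CC)CC)CC(=O)N(C)OC)ccc1O[Si](C)(C)C(C)(C)C
F4 | step 6 | tert-butyl (9S)-9-Ar-2-prenyl-3,5,7-trioxo-9-(triethylsilyloxy)nonanoate | CC(C)=CCC/C(C)=C/Cc1cc([C@@H](O[Si](CC)(CC)CC)CC(=O)CC(=O)CC(=O)C(CC=C(C)C)C(=O)OC(C)(C)C)ccc1O[Si](C)(C)C(C)(C)C
F5 | step 7 | 4-[(2S)-2-Ar-4-oxo-3,4-dihydro-2H-pyran-6-yl]-3-oxo-2-prenylbutanoic acid | CC(C)=CCC/C(C)=C/Cc1cc([C@@H]2CC(=O)C=C(CC(=O)C(CC=C(C)C)C(=O)O)O2)ccc1O[Si](C)(C)C(C)(C)C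
F6 | step 7 | mixed trifluoroacetic anhydride of F5 | CC(C)=CCC/C(C)=C/Cc1cc([C@@H]2CC(=O)C=C(CC(=O)C(CC=C(C)C)C(=O)OC(=O)C(F)(F)F)O2)ccc1O[Si](C)(C)C(C)(C)C
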